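**Plan**
- Retrosynthesis: the C3–H of the flavone is first traced back to C3–Cl. The two ring bonds to C3 (C2–C3 and C3–C4 of pyranone ring C) are then cut, which removes C3 as dichlorocarbene (from chloroform) and contracts ring C to the furan ring of a 2-aryl-3-silyloxybenzofuran.
- Enabling feature: C3 is the only unsubstituted atom of ring C, a lone CH between C2 (bonded to O1 and ring B) and the C4 carbonyl, so it can be inserted as one carbon into the O–C=C–O enol ether bond of the benzofuran.
- The benzofuran is cut at O–Si, at the furan C2–C3 bond (carbanion acylation) and at the benzylic O–CH2 bond (Williamson), giving methyl 2-hydroxy-4,5-dimethoxybenzoate (ring A) and 3,4,5-trimethoxybenzyl chloride (ring B).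
- Forward order: ether link, furan ring closure, O-silylation, furan-to-pyranone expansion that creates ring C, removal of the chlorine.
- Stereochemistry: the target has no stereocentre; the racemic centres that appear on the way (C2 of the benzofuranone, the cyclopropane) are erased again.

Key step: step 4

Assumption: all five methoxy groups are carried unchanged from the two commercial arenes, commercial LDA solution is used, and the silyl group is taken to leave step 4 as its chloride.

**Step 1**
Reactants: 1 methyl 2-hydroxy-4,5-dimethoxybenzoate; 2 5-(chloromethyl)-1,2,3-trimethoxybenzene (3,4,5-trimethoxybenzyl chloride)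
Product: 3 methyl 4,5-dimethoxy-2-[(3,4,5-trimethoxyphenyl)methoxy]benzoate
Conditions: K2CO3, DMF, 60 °C
Reagents that add atoms: none
Why: Williamson ether synthesis, in which the carbonate-generated salicylate phenoxide displaces the reactive benzylic chloride of 2 by SN2 and no other site of either partner is alkylated.

**Step 2**
Reactants: 3 methyl 4,5-dimethoxy-2-[(3,4,5-trimethoxyphenyl)methoxy]benzoate
Product: 5 5,6-dimethoxy-2-(3,4,5-trimethoxyphenyl)-1-benzofuran-3(2H)-one (racemic), via lithium benzofuran-3-olate 4 (not isolated)
Conditions: LiN(CH(CH3)2)2 (2.2 equiv), THF, −78 → 0 °C; then degassed 1 M HCl, argon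
Reagents that add atoms: none
Why: Intramolecular Claisen-type (Dieckmann-like) acylation, in which the amide base removes a benzylic proton next to the aryl ether oxygen, the carbanion adds 5-exo-trig to the neighbouring methyl ester with loss of methoxide, and the second equivalent of base holds the product as the aromatic 3-oxidobenzofuran 4 until the acidic quench; the C2 centre of 5 is racemic and disappears in step 3.

**Step 3**
Reactants: 5 5,6-dimethoxy-2-(3,4,5-trimethoxyphenyl)-1-benzofuran-3(2H)-one
Product: 6 3-(tert-butyldimethylsilyloxy)-5,6-dimethoxy-2-(3,4,5-trimethoxyphenyl)-1-benzofuran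
Conditions: t-BuMe2SiOSO2CF3, Et3N, CH2Cl2, 0 °C
Reagents that add atoms: tert-butyldimethylsilyl trifluoromethanesulfonate, CC(C)(C)[Si](C)(C)OS(=O)(=O)C(F)(F)F
Why: Silyl enol ether formation by soft enolisation, where O-silylation is favoured over C-silylation because it aromatises the five-membered ring to the benzofuran.

**Step 4**
Reactants: 6 3-(tert-butyldimethylsilyloxy)-5,6-dimethoxy-2-(3,4,5-trimethoxyphenyl)-1-benzofuran; 7 chloroform
Product: 10 3-chloro-6,7-dimethoxy-2-(3,4,5-trimethoxyphenyl)chromen-4-one, via dichlorocyclopropane adduct 8 (not isolated), via silyloxychromenylium chloride 9 (not isolated)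
Conditions: CHCl3 (excess), KOC(CH3)3 (added in portions), hexane, −20 °C → rt
Reagents that add atoms: chloroform (compound 7), ClC(Cl)Cl
Why: Proposed new method: KOC(CH3)3 deprotonates chloroform and alpha-elimination of chloride gives singlet dichlorocarbene, which adds as an electrophile in a concerted [2+1] step to the C2=C3 enol ether bond of 6 to form the cis-fused dichlorocyclopropane 8. Ring strain and donation from O1 at one terminus and the silyloxy oxygen at the other then drive a thermal two-electron disrotatory cyclopropyl-to-allyl opening in which the endo chloride departs and the old C2–C3 bond breaks, giving the aromatic 4-silyloxychromenylium chloride 9, from which chloride removes the silyl group to unveil the C4 carbonyl of 10. The net result is that C2–C3 and C3–C4 of the flavone are formed and the carbene carbon becomes C3 with one chlorine left on it. Ring C is closed by ring expansion and not by cyclisation of a chain: a [2+1] cycloaddition onto the furan followed by electrocyclic cleavage of the shared bond turns the five-membered ring into the six-membered pyranone. The closest known reaction types are the dihalocarbene ring expansion of cyclic silyl enol ethers to 2-halocycloalkenones and the Ciamician–Dennstedt expansion of pyrroles and indoles, the 3-silyloxybenzofuran being the untested substrate class. No stereocentre remains (those of 8 are transient); the step needs attack on the enol ether bond and not on the two methoxylated benzene rings, which the twofold oxygen donation into the non-benzenoid C2=C3 bond secures, and it needs the silyl ether to outlast the alkoxide, which the bulky tert-butyldimethylsilyl group and slow addition of base into excess chloroform at low temperature should provide.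

**Step 5**
Reactants: 10 3-chloro-6,7-dimethoxy-2-(3,4,5-trimethoxyphenyl)chromen-4-one
Product: 11 prosogerin C, 6,7-dimethoxy-2-(3,4,5-trimethoxyphenyl)chromen-4-one
Conditions: Pd(OAc)2 (5 mol%), P(C6H11)3 (10 mol%), HCO2Na, DMF, 90 °C
Reagents that add atoms: none
Why: Palladium-catalysed transfer hydrodehalogenation, in which zerovalent palladium formed in situ inserts into the C3–Cl bond (activated as an alpha-chloro enone), formate replaces chloride and loses CO2 to give a palladium hydride, and reductive elimination forms the C3–H bond while the aryl methyl ethers and the pyranone stay intact.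

**Compound list**
1 | methyl 2-hydroxy-4,5-dimethoxybenzoate | COC(=O)c1cc(OC)c(OC)cc1O | starting material
2 | 5-(chloromethyl)-1,2,3-trimethoxybenzene | COc1cc(CCl)cc(OC)c1OC | starting material
3 | methyl 4,5-dimethoxy-2-[(3,4,5-trimethoxyphenyl)methoxy]benzoate | COC(=O)c1cc(OC)c(OC)cc1OCc1cc(OC)c(OC)c(OC)c1 | intermediate
4 | lithium 5,6-dimethoxy-2-(3,4,5-trimethoxyphenyl)-1-benzofuran-3-olate (formed in the flask) | COc1cc2oc(-c3cc(OC)c(OC)c(OC)c3)c([O-])c2cc1OC.[Li+] | intermediate
5 | 5,6-dimethoxy-2-(3,4,5-trimethoxyphenyl)-1-benzofuran-3(2H)-one (racemic) | COc1cc2OC(c3cc(OC)c(OC)c(OC)c3)C(=O)c2cc1OC | intermediate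
6 | 3-(tert-butyldimethylsilyloxy)-5,6-dimethoxy-2-(3,4,5-trimethoxyphenyl)-1-benzofuran | COc1cc2oc(-c3cc(OC)c(OC)c(OC)c3)c(O[Si](C)(C)C(C)(C)C)c2cc1OC | intermediate
7 | chloroform | ClC(Cl)Cl | starting material
8 | 6b-(tert-butyldimethylsilyloxy)-1,1-dichloro-4,5-dimethoxy-1a-(3,4,5-trimethoxyphenyl)-1a,6b-dihydro-1H-cyclopropa[b][1]benzofuran (racemic, cis-fused, formed in the flask) | COc1cc2OC3(c4cc(OC)c(OC)c(OC)c4)C(Cl)(Cl)C3(O[Si](C)(C)C(C)(C)C)c2cc1OC | intermediate
9 | 4-(tert-butyldimethylsilyloxy)-3-chloro-6,7-dimethoxy-2-(3,4,5-trimethoxyphenyl)chromenylium chloride (formed in the flask) | COc1cc2[o+]c(-c3cc(OC)c(OC)c(OC)c3)c(Cl)c(O[Si](C)(C)C(C)(C)C)c2cc1OC.[Cl-] | intermediate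
10 | 3-chloro-6,7-dimethoxy-2-(3,4,5-trimethoxyphenyl)chromen-4-one | COc1cc2oc(-c3cc(OC)c(OC)c(OC)c3)c(Cl)c(=O)c2cc1OC | intermediate
11 | prosogerin C, 6,7-dimethoxy-2-(3,4,5-trimethoxyphenyl)chromen-4-one | COc1cc2oc(-c3cc(OC)c(OC)c(OC)c3)cc(=O)c2cc1OC | target

**Step count**
Total steps: 5. Longest linear sequence: 5 steps (1 → 3 → 5 → 6 → 10 → 11).

**Steps most likely to fail**

1. Step 4 (new method). The alkoxide may strip the silyl group from 6 before the carbene arrives, so that the freed enolate is dichloromethylated at C2 instead of being expanded. The cyclopropane may also fail to ionise cleanly, or tert-butoxide may open the chlorochromone at C2. The fallback uses known chemistry, sets out from 3 and returns at 11. Crossed Claisen condensation of ester 3 with the sodium enolate of commercial 1-(3,4,5-trimethoxyphenyl)ethanone (NaH, THF, reflux) should give 1-{4,5-dimethoxy-2-[(3,4,5-trimethoxyphenyl)methoxy]phenyl}-3-(3,4,5-trimethoxyphenyl)propane-1,3-dione F1. Hydrogenolysis of the benzyl ether (H2, Pd/C, ethyl acetate) should free the phenol to give 1-(2-hydroxy-4,5-dimethoxyphenyl)-3-(3,4,5-trimethoxyphenyl)propane-1,3-dione F2. Acid-catalysed cyclodehydration (catalytic H2SO4, acetic acid, 100 °C) then closes ring C and gives 11 directly.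

2. Step 2. Benzylic deprotonation may be too slow, which would let [1,2]-Wittig rearrangement of the benzyl aryl ether anion or addition of the amide base to the ester compete. The benzofuranone may also be oxidised by air at C2 during work-up. The fallback makes the carbon that becomes C2 more acidic with a removable ester; it sets out from 1 and returns at 5. Commercial methyl (3,4,5-trimethoxyphenyl)acetate is brominated through its lithium enolate (LiN(SiMe3)2, THF, −78 °C, then N-bromosuccinimide) to methyl 2-bromo-2-(3,4,5-trimethoxyphenyl)acetate F3. O-Alkylation of 1 with it (K2CO3, acetone, reflux) should give methyl 2-[2-methoxy-2-oxo-1-(3,4,5-trimethoxyphenyl)ethoxy]-4,5-dimethoxybenzoate F4. Dieckmann condensation of the now readily formed ester enolate (NaH, THF, 0 °C → rt) should give methyl 5,6-dimethoxy-3-oxo-2-(3,4,5-trimethoxyphenyl)-2,3-dihydro-1-benzofuran-2-carboxylate F5. Krapcho dealkoxycarbonylation (LiCl, wet DMSO, 130 °C, argon) then delivers 5.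

3. Step 5. Insertion of zerovalent palladium into the C–Cl bond may be sluggish, or the palladium hydride may add across C2=C3 and cause over-reduction. The fallback accepts the over-reduction and corrects it afterwards; it sets out from 10 and returns at 11. Hydrogenation (H2, 1 atm, Pd/C, NaOAc, ethyl acetate–methanol) is run until the chlorine is gone, allowing C2=C3 to be saturated, to give 6,7-dimethoxy-2-(3,4,5-trimethoxyphenyl)chroman-4-one F6 (racemic). Dehydrogenation with catalytic I2 in DMSO at 120 °C, a standard flavanone-to-flavone oxidation, then gives 11.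

**Further compounds**
F1 | step 4 | 1-{4,5-dimethoxy-2-[(3,4,5-trimethoxyphenyl)methoxy]phenyl}-3-(3,4,5-trimethoxyphenyl)propane-1,3-dione | COc1cc(OCc2cc(OC)c(OC)c(OC)c2)c(C(=O)CC(=O)c2cc(OC)c(OC)c(OC)c2)cc1OC
F2 | step 4 | 1-(2-hydroxy-4,5-dimethoxyphenyl)-3-(3,4,5-trimethoxyphenyl)propane-1,3-dione | COc1cc(O)c(C(=O)CC(=O)c2cc(OC)c(OC)c(OC)c2)cc1OC
F3 | step 2 | methyl 2-bromo-2-(3,4,5-trimethoxyphenyl)acetate (racemic) | COC(=O)C(Br)c1cc(OC)c(OC)c(OC)c1
F4 | step 2 | methyl 2-[2-methoxy-2-oxo-1-(3,4,5-trimethoxyphenyl)ethoxy]-4,5-dimethoxybenzoate (racemic) | COC(=O)c1cc(OC)c(OC)cc1OC(C(=O)OC)c1cc(OC)c(OC)c(OC)c1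
F5 | step 2 | methyl 5,6-dimethoxy-3-oxo-2-(3,4,5-trimethoxyphenyl)-2,3-dihydro-1-benzofuran-2-carboxylate (racemic) | COC(=O)C1(c2cc(OC)c(OC)c(OC)c2)Oc2cc(OC)c(OC)cc2C1=O
F6 | step 5 | 6,7-dimethoxy-2-(3,4,5-trimethoxyphenyl)chroman-4-one (racemic) | COc1cc2OC(c3cc(OC)c(OC)c(OC)c3)CC(=O)c2cc1OC
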